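**Plan**

- Cuts: C12–C13 (sp3–sp2 coupling of the side chain). C8=C17 and C2–OAc go back to the carbonyl or carbinol level. C3–C4 of ring A is cut together with the re-formation of a C4–C7 bond that the target does not contain.
- Enabling feature: the gem-dimethyl carbon C4 and C7 are the two ends of the chain C4–C5–C6–C7, and C7 is α to C8, the carbon of the exocyclic methylene (a masked ketone). A C4–C7 bond turns ring B plus C4 into the bicyclo[3.1.1]heptan-2-one (pinane) core of (+)-verbenone. This strained bond, α,β to C8=O, can ionise to a C4 cation and a C8 enol ester.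
- Forward order: ring B (with C4, C18–C20) is bought in 1. C1–C3 (allyl) go on C10 and C11–C12 on C9. The cyclobutane is then broken and ring A closed at C3–C4 in one operation, as the last ring. C17, the C2 correction and the C13–C16 unit follow.
- Stereochemistry: C5 comes from the chiral pool. C10 comes from addition anti to the temporary CMe2 bridge, which fixes the trans fusion before ring A exists. C9 is set by equilibration next to C8=O. C2 is set by hydride attack opposite the two axial methyls. 13Z comes from anti hydroiodination and a stereoretentive coupling.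

Key step: step 3

Assumption: (1R,5R)-(+)-verbenone is taken as purchasable (it is otherwise one allylic oxidation away from (+)-α-pinene). Labdane numbering is used for all intermediates.

**Step 1**
Reactants: 1 (1R,5R)-(+)-verbenone
Product: 2 4-allyl-4,6,6-trimethyl-2-(trimethylsilyloxy)bicyclo[3.1.1]hept-2-ene, allyl anti to the CMe2 bridge (C1 α, C20 β at C10)
Conditions: allylMgBr, CuBr·SMe2, Me3SiCl, THF, −78 °C
Reagents that add atoms: allylmagnesium bromide C=CC[Mg]Br; chlorotrimethylsilane C[Si](C)(C)Cl
Why: Me3SiCl-accelerated conjugate addition of an allylcopper reagent, a reaction type that tolerates β,β-disubstituted enones, should deliver the allyl group to C10 from the face opposite the CMe2 bridge, which sets the quaternary centre with C1 anti to C4 and traps the enolate as its silyl enol ether.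

**Step 2**
Reactants: 2 silyl enol ether
Product: 4 methyl 2-(4-allyl-4,6,6-trimethyl-2-oxobicyclo[3.1.1]hept-3-yl)acetate (allyl and CH2CO2Me both anti to the CMe2 bridge), via lithium enolate 3 (not isolated)
Conditions: MeLi, THF, 0 °C; then DMPU, BrCH2CO2Me, −78 → 0 °C
Reagents that add atoms: methyl bromoacetate COC(=O)CBr
Why: Cleavage of the silyl enol ether with MeLi gives the regiodefined lithium enolate (C7 is a bridgehead and cannot enolise), whose SN2 alkylation by the activated bromide should occur anti to the CMe2 bridge; the C9 configuration is provisional and is corrected in step 4.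

**Step 3**
Reactants: 4 allyl pinanone ester
Product: 6 methyl 2α,8-diacetoxy-9-epi-13,14,15,16,17-pentanorlabd-7-en-12-oate (trans-fused; 5α-H; 10β-Me; 9α-CH2CO2Me), via ring-opened C4 cation 5 (not isolated)
Conditions: Ac2O, BF3·OEt2 (30 mol %), Zn(OAc)2 (30 mol %), 0 °C → rt
Reagents that add atoms: acetic anhydride CC(=O)OC(C)=O
Why: Proposed new method: acylative activation of the C8 carbonyl should trigger heterolysis of the strained C4–C7 cyclobutane bond, which lies α,β to C8=O and overlaps with its π* orbital, to give the C7=C8 enol acetate and the tertiary cation 5, whose C4 is then attacked by the terminal carbon C3 of the allyl group while acetate adds to C2. The closest known reaction types are the BF3·OEt2/Zn(OAc)2/Ac2O opening of pinan-2-one cyclobutanes (there ended by acetate capture or proton loss) and the solvolytic cyclisation of a tertiary cation onto a pendant vinyl group with solvent capture of the secondary carbon; only their merger is new. Ring A closes 6-endo-trig through a chair-like transition state, since the 5-exo alternative would leave a primary cation. C5 and C10 are not touched, so the trans fusion follows from the anti relation of C4 and C1 fixed in step 1, and the only new stereocentre, C2, should receive an equatorial (α) acetate by anti addition across C2=C3, which does not matter because it is erased in step 6. The step needs C–C capture to beat proton loss from C4, hydride migration from C5 and acetate capture at C4. This is secured by the two arms being held trans-diequatorial and gauche on ring B, by the gem-dimethyl effect, by the reversibility of acetate capture at a tertiary centre under BF3, and by Zn(OAc)2 buffering the medium.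

**Step 4**
Reactants: 6 bicyclic diacetate
Product: 7 methyl 2α-hydroxy-8-oxo-13,14,15,16,17-pentanorlabdan-12-oate (9β side chain, 9α-H)
Conditions: K2CO3 (cat.), MeOH, rt
Reagents that add atoms: none
Why: Base-catalysed transesterification frees the C8 ketone and the C2 alcohol, and the enolisable C9 centre should equilibrate to the equatorial (β) side chain of the trans-decalone.

**Step 5**
Reactants: 7 hydroxy keto ester
Product: 8 methyl 2α-hydroxy-13,14,15,16-tetranorlabd-8(17)-en-12-oate
Conditions: Ph3PCH3Br, KN(SiMe3)2, THF, 0 → 45 °C
Reagents that add atoms: methyltriphenylphosphonium bromide C[P+](c1ccccc1)(c1ccccc1)c1ccccc1.[Br-]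
Why: Wittig methylenation is the standard way to turn hindered 8-oxo decalins of this family into the 8(17)-ene, excess ylide covers the free hydroxyl, and C9 is already in its stable configuration.

**Step 6**
Reactants: 8 hydroxy ester
Product: 9 methyl 2-oxo-13,14,15,16-tetranorlabd-8(17)-en-12-oate
Conditions: Dess–Martin periodinane, CH2Cl2, 0 °C → rt
Reagents that add atoms: none
Why: Dess–Martin oxidation of a secondary alcohol leaves the alkene and ester untouched and removes the provisional C2 stereocentre.

**Step 7**
Reactants: 9 keto ester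
Product: 10 13,14,15,16-tetranorlabd-8(17)-ene-2β,12-diol
Conditions: LiAlH4, THF, −78 → 0 °C
Reagents that add atoms: none
Why: In this hydride reduction the β face of C2=O is closed by the two syn-axial methyl groups on C4 and C10, so hydride should arrive from the α face and give the axial 2β-alcohol, while the ester is reduced to the primary alcohol in the same operation.

**Step 8**
Reactants: 10 diol
Product: 11 2β,12-diacetoxy-13,14,15,16-tetranorlabd-8(17)-ene
Conditions: Ac2O, Et3N, DMAP (cat.), CH2Cl2, reflux
Reagents that add atoms: acetic anhydride CC(=O)OC(C)=O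
Why: DMAP-catalysed acylation is run under forcing conditions at this robust stage because the 2β-hydroxyl is buried between two syn-axial methyl groups.

**Step 9**
Reactants: 11 diacetate
Product: 12 2β-acetoxy-13,14,15,16-tetranorlabd-8(17)-en-12-ol
Conditions: K2CO3 (cat.), MeOH, 0 °C
Reagents that add atoms: none
Why: Chemoselective methanolysis should remove only the exposed primary acetate, since the same shielding that slows acylation at C2 slows its cleavage.

**Step 10**
Reactants: 12 acetoxy alcohol
Product: 13 2β-acetoxy-12-iodo-13,14,15,16-tetranorlabd-8(17)-ene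
Conditions: PPh3, I2, imidazole, CH2Cl2, 0 °C
Reagents that add atoms: iodine II
Why: Appel iodination of a primary alcohol with iodine pre-complexed to PPh3 avoids iodoetherification of the 8(17)-alkene.

**Step 11**
Reactants: 14 but-2-ynoic acid
Product: 15 2-(trimethylsilyl)ethyl but-2-ynoate
Conditions: Me3SiCH2CH2OH, DCC, DMAP (cat.), CH2Cl2, 0 °C → rt
Reagents that add atoms: 2-(trimethylsilyl)ethanol C[Si](C)(C)CCO
Why: Steglich esterification installs an ester that can later be removed without touching an acetate.

**Step 12**
Reactants: 15 alkynoate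
Product: 16 2-(trimethylsilyl)ethyl (Z)-3-iodobut-2-enoate
Conditions: NaI, AcOH, 80 °C
Reagents that add atoms: sodium iodide [Na+].[I-]
Why: Hydroiodination of an alkynoate by conjugate addition of iodide and anti protonation places iodine cis to the ester, which is the geometry needed for 13Z.

**Step 13**
Reactants: 13 iodide; 16 (Z)-iodoenoate
Product: 18 2-(trimethylsilyl)ethyl 2β-acetoxylabda-8(17),13Z-dien-15-oate, via alkylzinc iodide 17 (not isolated)
Conditions: Zn dust, LiCl, THF, 40 °C; then 16, Pd(PPh3)4 (5 mol %), THF, rt
Reagents that add atoms: none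
Why: Zinc insertion into the primary iodide followed by Negishi coupling forms C12–C13 with retention of the alkenyl iodide geometry and tolerates both esters and the 1,1-disubstituted alkene.

**Step 14**
Reactants: 18 silylethyl ester
Product: 20 (2R,5S,9S,10S,13Z)-2-acetoxylabda-8(17),13-dien-15-oic acid (target), via tetrabutylammonium carboxylate 19 (not isolated)
Conditions: Bu4NF, THF, 0 °C → rt; then dilute aq. HCl
Reagents that add atoms: none
Why: Fluoride-induced β-elimination of the 2-(trimethylsilyl)ethyl ester frees the acid under conditions that leave the hindered acetate, the Z-enoate and the exocyclic alkene unchanged.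

**Compound list**

1 | (1R,5R)-(+)-verbenone | CC1=CC(=O)[C@@H]2C[C@H]1C2(C)C | starting material
2 | allylated silyl enol ether | C=CC[C@]1(C)C=C(O[Si](C)(C)C)[C@@H]2C[C@H]1C2(C)C | intermediate
3 | lithium enolate | C=CC[C@]1(C)C=C([O-])[C@@H]2C[C@H]1C2(C)C.[Li+] | intermediate
4 | allyl pinanone ester | C=CC[C@]1(C)[C@H](CC(=O)OC)C(=O)[C@@H]2C[C@H]1C2(C)C | intermediate
5 | ring-opened C4 cation (C8 enol acetate) | C=CC[C@]1(C)[C@H](CC(=O)OC)C(OC(C)=O)=CC[C@H]1[C+](C)C | intermediate
6 | bicyclic 2α,8-diacetate | COC(=O)C[C@@H]1C(OC(C)=O)=CC[C@H]2C(C)(C)C[C@H](OC(C)=O)C[C@]12C | intermediate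
7 | 2α-hydroxy-8-oxo ester | COC(=O)C[C@H]1C(=O)CC[C@H]2C(C)(C)C[C@H](O)C[C@]12C | intermediate
8 | 2α-hydroxy-8(17)-ene ester | COC(=O)C[C@H]1C(=C)CC[C@H]2C(C)(C)C[C@H](O)C[C@]12C | intermediate
9 | 2-oxo-8(17)-ene ester | COC(=O)C[C@H]1C(=C)CC[C@H]2C(C)(C)CC(=O)C[C@]12C | intermediate
10 | 2β,12-diol | OCC[C@H]1C(=C)CC[C@H]2C(C)(C)C[C@@H](O)C[C@]12C | intermediate
11 | 2β,12-diacetate | CC(=O)OCC[C@H]1C(=C)CC[C@H]2C(C)(C)C[C@@H](OC(C)=O)C[C@]12C | intermediate
12 | 2β-acetoxy-12-ol | OCC[C@H]1C(=C)CC[C@H]2C(C)(C)C[C@@H](OC(C)=O)C[C@]12C | intermediate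
13 | 2β-acetoxy-12-iodide | ICC[C@H]1C(=C)CC[C@H]2C(C)(C)C[C@@H](OC(C)=O)C[C@]12C | intermediate
14 | but-2-ynoic acid | CC#CC(=O)O | starting material
15 | 2-(trimethylsilyl)ethyl but-2-ynoate | CC#CC(=O)OCC[Si](C)(C)C | intermediate
16 | 2-(trimethylsilyl)ethyl (Z)-3-iodobut-2-enoate | C/C(I)=C/C(=O)OCC[Si](C)(C)C | intermediate
17 | alkylzinc iodide | I[Zn]CC[C@H]1C(=C)CC[C@H]2C(C)(C)C[C@@H](OC(C)=O)C[C@]12C | intermediate
18 | silylethyl ester of the target | C=C1CC[C@H]2C(C)(C)C[C@@H](OC(C)=O)C[C@]2(C)[C@H]1CC/C(C)=C\C(=O)OCC[Si](C)(C)C | intermediate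
19 | tetrabutylammonium carboxylate | C=C1CC[C@H]2C(C)(C)C[C@@H](OC(C)=O)C[C@]2(C)[C@H]1CC/C(C)=C\C(=O)[O-].CCCC[N+](CCCC)(CCCC)CCCC | intermediate
20 | 2β-acetoxylabda-8(17),13Z-dien-15-oic acid | C=C1CC[C@H]2C(C)(C)C[C@@H](OC(C)=O)C[C@]2(C)[C@H]1CC/C(C)=C\C(=O)O | target

Total step count: 14. Longest linear sequence: 12 (steps 1–10, 13, 14).

**Steps most likely to fail**

**1. Step 3.**
- What may go wrong: proton loss from the C4 cation, hydride migration from C5 (loss of the C5 configuration), or acylation of the vinyl group may outrun the C–C capture by a weak π-nucleophile.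
- Fallback, from 4 back to 10, with the two events separated and a much stronger nucleophile at the ketone oxidation level. Wacker–Tsuji oxidation of the allyl group (PdCl2, CuCl, O2, DMF–H2O) gives the methyl ketone F1.
- The BF3·OEt2/Zn(OAc)2/Ac2O opening, now run in its known form without a π-nucleophile, gives the enol acetate tertiary acetate F2. Soft enolisation (Me3SiOTf, Et3N) gives the terminal silyl enol ether F3.
- TiCl4 at −78 °C ionises the tertiary acetate, and the enol silane closes C3–C4 to give the 2-ketone enol acetate F4. This is a Lewis-acid α-tert-alkylation of a silyl enol ether, and C8 stays masked so that no aldol can compete.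
- LiBH(s-Bu)3 reduces C2 from the α face to the 2β-hydroxy enol acetate F5. K2CO3/MeOH frees the ketone and equilibrates C9 to give the 2β-hydroxy ketone F6. Wittig methylenation gives the 2β-hydroxy 8(17)-ene ester F7, and LiAlH4 then gives 10.

**2. Step 1.**
- What may go wrong: competing 1,2-addition of the allyl metal, or stalling at the hindered β-carbon.
- Fallback, from 1 back to 2, which uses the 1,2-addition instead of fighting it. AllylMgBr adds to C8=O from the face anti to the CMe2 bridge to give the tertiary allylic alcohol F8.
- Anionic oxy-Cope rearrangement (KH, 18-crown-6, THF) moves the allyl terminus suprafacially to C10 on the same α face. The resulting enolate is silylated with Me3SiCl to give 2.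

**3. Step 2.**
- What may go wrong: slow alkylation next to the quaternary C10, with proton transfer between enolate and product or attack on the ester carbonyl.
- Fallback, from 3 back to 4, which replaces the SN2 step by a carbonyl addition. Aldol addition of 3 to methyl glyoxylate gives the β-hydroxy ester F9.
- Mesylation and elimination (MsCl, Et3N, then DBU) give the alkylidene keto ester F10. Conjugate reduction of this ene-dicarbonyl with Zn/AcOH, followed by brief DBU equilibration, returns 4.

**Further compounds**

F1 | step 3 | acetonyl pinanone ester | CC(=O)C[C@]1(C)[C@H](CC(=O)OC)C(=O)[C@@H]2C[C@H]1C2(C)C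
F2 | step 3 | ring-opened enol acetate tertiary acetate | CC(=O)C[C@]1(C)[C@H](CC(=O)OC)C(OC(C)=O)=CC[C@H]1C(C)(C)OC(C)=O
F3 | step 3 | terminal silyl enol ether of F2 | C=C(O[Si](C)(C)C)C[C@]1(C)[C@H](CC(=O)OC)C(OC(C)=O)=CC[C@H]1C(C)(C)OC(C)=O
F4 | step 3 | bicyclic 2-ketone 8-enol acetate | COC(=O)C[C@@H]1C(OC(C)=O)=CC[C@H]2C(C)(C)CC(=O)C[C@]12C
F5 | step 3 | 2β-hydroxy 8-enol acetate | COC(=O)C[C@@H]1C(OC(C)=O)=CC[C@H]2C(C)(C)C[C@@H](O)C[C@]12C
F6 | step 3 | 2β-hydroxy-8-oxo ester | COC(=O)C[C@H]1C(=O)CC[C@H]2C(C)(C)C[C@@H](O)C[C@]12C
F7 | step 3 | 2β-hydroxy-8(17)-ene ester | COC(=O)C[C@H]1C(=C)CC[C@H]2C(C)(C)C[C@@H](O)C[C@]12C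
F8 | step 1 | 2-allylverbenol (allyl anti to the CMe2 bridge) | CC1=C[C@](O)(CC=C)[C@@H]2C[C@H]1C2(C)C
F9 | step 2 | glyoxylate aldol adduct (carbinol centre undefined) | C=CC[C@]1(C)[C@H](C(O)C(=O)OC)C(=O)[C@@H]2C[C@H]1C2(C)C
F10 | step 2 | alkylidene keto ester | C=CC[C@]1(C)/C(=C/C(=O)OC)C(=O)[C@@H]2C[C@H]1C2(C)C
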